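**Plan**
Cuts: first the two O–Si bonds, then C4a–C5 and C8–C8a of ring A, then C3–C1′ between ring C and ring B (C1′ is C6 of the chromene). Ring D is finally traced back to an aryl propargyl ether.
Enabling feature: on ring A, C5 bears OMe and C7 bears OH, so C5–C6–C7–C8 maps onto a 1,1-dimethoxy-3-silyloxybutadiene. C4a and C8a are the α- and β-carbons of the C4=O/O1 enone of ring C and can serve as the 2π partner once C4a carries a sulfinyl group.
Forward order: ring D is closed on the bromoarene ring B. Ring C is bought as a dihydropyranone, sulfenylated at its vinylic α-carbon and joined to ring B at C3. Ring A is annulated last.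
Stereochemistry: C3 is made racemic and is set as (R) on the finished skeleton by Ru-catalysed transfer hydrogenation with dynamic kinetic resolution to the (3R,4R)-cis-isoflavan-4-ol. Non-enolising reoxidation of C4 and buffered desilylation follow.

Key step: step 8

Assumption: the ketene-acetal diene is taken as a purchasable reagent, and the sulfoxide dienophile is used as its mixture of epimers at sulfur and C3, because both elements are erased or reset later.

Step 1
Reactants: 1 5-bromo-2-hydroxybenzaldehyde (5-bromosalicylaldehyde); 2 3-chloro-3-methylbut-1-yne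
Product: 3 5-bromo-2-[(2-methylbut-3-yn-2-yl)oxy]benzaldehyde
Conditions: K2CO3, KI (cat.), CuI (cat.), acetone, reflux
Reagents that add atoms: none
Why: Copper-catalysed O-propargylation (Williamson-type etherification through a copper-stabilised tertiary propargyl/allenylidene electrophile) is the standard way to aryl 1,1-dimethylpropargyl ethers and suits acidic, electron-poor phenols such as 1.

Step 2
Reactants: 3 5-bromo-2-[(2-methylbut-3-yn-2-yl)oxy]benzaldehyde
Product: 5 5-bromo-2-[(2-methylbut-3-yn-2-yl)oxy]phenol, via aryl formate 4 (not isolated)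
Conditions: mCPBA, CH2Cl2, 0 °C → rt; then K2CO3 (cat.), MeOH, rt
Reagents that add atoms: mCPBA, SMILES O=C(OO)c1cccc(Cl)c1
Why: In this Baeyer–Villiger (Dakin-type) oxidation the aryl group, activated by the ortho alkoxy donor, migrates to give formate 4, which base-catalysed methanolysis cleaves; running it before the chromene exists avoids epoxidation of its alkene, and the terminal alkyne is inert to the peracid.

Step 3
Reactants: 5 5-bromo-2-[(2-methylbut-3-yn-2-yl)oxy]phenol
Product: 6 {5-bromo-2-[(2-methylbut-3-yn-2-yl)oxy]phenoxy}(tert-butyl)dimethylsilane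
Conditions: TBSCl, imidazole, DMF, rt
Reagents that add atoms: TBSCl, SMILES CC(C)(C)[Si](C)(C)Cl
Why: Imidazole-promoted O-silylation of a phenol is routine, and the silyl ether masks the future 8-OH of the chromene through the enolate coupling, the cycloaddition and the oxidations.

Step 4
Reactants: 6 {5-bromo-2-[(2-methylbut-3-yn-2-yl)oxy]phenoxy}(tert-butyl)dimethylsilane
Product: 7 6-bromo-8-(tert-butyldimethylsilyloxy)-2,2-dimethyl-2H-chromene
Conditions: o-xylene, 145 °C
Reagents that add atoms: none
Why: The aromatic propargyl Claisen rearrangement goes to the only free ortho carbon, and enolisation, 1,5-hydrogen shift and oxa-6π electrocyclisation then close ring D, the gem-dimethyl group accelerating the [3,3] shift.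

Step 5
Reactants: 8 2,3-dihydro-4H-pyran-4-one
Product: 10 5-(phenylsulfanyl)-2,3-dihydro-4H-pyran-4-one, via chloro sulfide adduct 9 (not isolated)
Conditions: PhSH, NCS, CH2Cl2, 0 °C; then 8, −78 → 0 °C; then Et3N, 0 °C → rt
Reagents that add atoms: thiophenol, SMILES Sc1ccccc1; N-chlorosuccinimide, SMILES O=C1CCC(=O)N1Cl (chlorine of 9 only)
Why: This is an electrophilic α-sulfenylation of a β-alkoxy enone by addition–elimination, in which the enol-ether carbon C5 attacks sulfur, chloride caps the oxocarbenium carbon C6 and Et3N removes HCl; placing sulfur at this stage keeps the sulfenyl chloride away from the electron-rich chromene alkene.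

Step 6
Reactants: 10 5-(phenylsulfanyl)-2,3-dihydro-4H-pyran-4-one; 7 6-bromo-8-(tert-butyldimethylsilyloxy)-2,2-dimethyl-2H-chromene
Product: 13 racemic 3-[8-(tert-butyldimethylsilyloxy)-2,2-dimethyl-2H-chromen-6-yl]-5-(phenylsulfanyl)-2,3-dihydro-4H-pyran-4-one, via lithium enolate 11 (not isolated), via chlorozinc enolate 12 (not isolated)
Conditions: 10 (1.8 equiv), LiHMDS, THF, −78 °C; ZnCl2, −78 °C → rt; then 7, Pd(dba)2 (5 mol %), P(t-Bu)3 (5 mol %), THF, rt → 50 °C
Reagents that add atoms: LiHMDS, SMILES [Li+].C[Si](C)(C)[N-][Si](C)(C)C (lithium of 11 only); ZnCl2, SMILES Cl[Zn]Cl (zinc and chlorine of 12 only)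
Why: Palladium-catalysed α-arylation of a ketone enolate in its Negishi-type zinc form is known for the α′-position of cyclic vinylogous esters; C3 is the only enolisable carbon of 10, the covalent zinc enolate resists β-elimination of O1 and spares the aryl silyl ether, and C3 forms without control (racemic) to be set in step 10.

Step 7
Reactants: 13 racemic 3-[8-(tert-butyldimethylsilyloxy)-2,2-dimethyl-2H-chromen-6-yl]-5-(phenylsulfanyl)-2,3-dihydro-4H-pyran-4-one
Product: 14 racemic 3-[8-(tert-butyldimethylsilyloxy)-2,2-dimethyl-2H-chromen-6-yl]-5-(phenylsulfinyl)-2,3-dihydro-4H-pyran-4-one (mixture of epimers at sulfur)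
Conditions: mCPBA (1.0 equiv), CH2Cl2, −78 → −40 °C
Reagents that add atoms: mCPBA, SMILES O=C(OO)c1cccc(Cl)c1
Why: Chemoselective sulfide-to-sulfoxide oxidation with one equivalent of peracid at low temperature works because sulfur reacts far faster than the chromene alkene or the acceptor-substituted enol ether, and the uncontrolled sulfur stereocentre is lost again in step 8.

Step 8
Reactants: 14 racemic 3-[8-(tert-butyldimethylsilyloxy)-2,2-dimethyl-2H-chromen-6-yl]-5-(phenylsulfinyl)-2,3-dihydro-4H-pyran-4-one; 15 1,1-dimethoxy-3-(trimethylsilyloxy)buta-1,3-diene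
Product: 19 racemic 3-[8-(tert-butyldimethylsilyloxy)-2,2-dimethyl-2H-chromen-6-yl]-7-hydroxy-5-methoxychroman-4-one, via cycloadduct 16 (not isolated), via cyclohexadiene acetal 17 (not isolated), via trimethylsilyl ether 18 (not isolated)
Conditions: 15 (3 equiv), Eu(fod)3 (10 mol %), toluene, 60 → 100 °C; then AcOH–THF–H2O, rt
Reagents that add atoms: none
Why: Proposed new method: the CH2 terminus of 15, where the three oxygen donors concentrate the HOMO coefficient, bonds to C8a (C6 of the pyranone, the β-carbon of the enone) and the ketene-acetal carbon bonds to the sulfinyl-bearing C4a (C5 of the pyranone), either in one asynchronous [4+2] event or as a Mukaiyama–Michael addition followed by collapse of the sulfinyl-stabilised enolate onto the dialkoxycarbenium ion. Ring A is thereby closed as a six-membered carbocycle by an intermolecular, suprafacial [4+2] annulation across C4a=C8a, which places the sulfinyl group and H-8a cis in 16. This cis relation is what the thermal syn-elimination of benzenesulfenic acid requires (H-8a is the only β-hydrogen), the cross-conjugated acetal 17 then loses methanol by 1,4-elimination to give arene 18, and the labile aryl trimethylsilyl ether is hydrolysed in the mildly acidic work-up that leaves the tert-butyldimethylsilyl ether in place. The closest known reaction type is the cycloaddition–aromatisation of 1,1-dialkoxy-3-silyloxy dienes with sulfinyl- or haloquinones, 2-sulfinylcycloalkenones and 3-acylchromones; new here is a monocyclic β-alkoxy enone as 2π partner, whose deactivating ring oxygen is offset by the sulfinyl acceptor, by Eu(fod)3 chelated between S–O and C4=O, and by an excess of the diene. No lasting stereocentre is formed, since C4a and C8a end up sp2 and C3 stays racemic until step 10. The step needs regioselectivity (OMe on C5, OH on C7), secured by the matched polarisation of enone and diene, and site selectivity for C4a=C8a over the chromene C3=C4 bond, secured because that alkene is electron-rich and inert to a nucleophilic diene.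

Step 9
Reactants: 19 racemic 3-[8-(tert-butyldimethylsilyloxy)-2,2-dimethyl-2H-chromen-6-yl]-7-hydroxy-5-methoxychroman-4-one
Product: 20 racemic 3-[8-(tert-butyldimethylsilyloxy)-2,2-dimethyl-2H-chromen-6-yl]-5-methoxy-7-(triisopropylsilyloxy)chroman-4-one
Conditions: TIPSCl, imidazole, DMF, rt
Reagents that add atoms: TIPSCl, SMILES CC(C)[Si](Cl)(C(C)C)C(C)C
Why: Imidazole-promoted O-silylation of the acidic 7-OH uses the bulkier triisopropylsilyl group because a silyl ether para to the carbonyl behaves as a vinylogous silyl ester and must survive the amine–formate medium, whereas a free 7-OH would deactivate the ketone and interfere with the periodinane.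

Step 10
Reactants: 20 racemic 3-[8-(tert-butyldimethylsilyloxy)-2,2-dimethyl-2H-chromen-6-yl]-5-methoxy-7-(triisopropylsilyloxy)chroman-4-one
Product: 21 (3R,4R)-3-[8-(tert-butyldimethylsilyloxy)-2,2-dimethyl-2H-chromen-6-yl]-5-methoxy-7-(triisopropylsilyloxy)chroman-4-ol (cis)
Conditions: RuCl[(R,R)-TsDPEN](p-cymene) (3 mol %), HCO2H–Et3N (1:1), EtOAc, 40 °C
Reagents that add atoms: none
Why: Noyori–Ikariya asymmetric transfer hydrogenation with dynamic kinetic resolution is precedented on isoflavanones: Et3N racemises C3 through the enol, the (R,R)-catalyst delivers hydride to the carbonyl face that gives (4R) and turns over only the (3R)-ketone, in which hydride arrives anti to the 3-aryl group, so the (3R,4R)-cis alcohol should result while the chromene alkene is left alone.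

Step 11
Reactants: 21 (3R,4R)-3-[8-(tert-butyldimethylsilyloxy)-2,2-dimethyl-2H-chromen-6-yl]-5-methoxy-7-(triisopropylsilyloxy)chroman-4-ol
Product: 22 (3R)-3-[8-(tert-butyldimethylsilyloxy)-2,2-dimethyl-2H-chromen-6-yl]-5-methoxy-7-(triisopropylsilyloxy)chroman-4-one
Conditions: Dess–Martin periodinane, NaHCO3, CH2Cl2, 0 °C → rt
Reagents that add atoms: none
Why: Dess–Martin oxidation under bicarbonate buffer removes the auxiliary C4 stereocentre under non-enolising conditions, so the (R) configuration at C3 should be kept, and the buffer protects the electron-rich benzylic alcohol from acid-induced ionisation.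

Step 12
Reactants: 22 (3R)-3-[8-(tert-butyldimethylsilyloxy)-2,2-dimethyl-2H-chromen-6-yl]-5-methoxy-7-(triisopropylsilyloxy)chroman-4-one
Product: 23 (3R)-7-hydroxy-3-(8-hydroxy-2,2-dimethyl-2H-chromen-6-yl)-5-methoxychroman-4-one (target)
Conditions: TBAF, AcOH, THF, 0 °C
Reagents that add atoms: none
Why: Fluoride-mediated cleavage of both aryl silyl ethers with acetic acid as buffer keeps phenoxide and fluoride basicity low, so the enolisable C3–H should not epimerise and the acid-sensitive chromene is untouched.

**Compound list**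
1 | 5-bromo-2-hydroxybenzaldehyde | O=Cc1cc(Br)ccc1O | starting material
2 | 3-chloro-3-methylbut-1-yne | CC(C)(Cl)C#C | starting material
3 | 5-bromo-2-[(2-methylbut-3-yn-2-yl)oxy]benzaldehyde | O=Cc1cc(Br)ccc1OC(C)(C)C#C | intermediate
4 | 5-bromo-2-[(2-methylbut-3-yn-2-yl)oxy]phenyl formate (not isolated) | O=COc1cc(Br)ccc1OC(C)(C)C#C | intermediate
5 | 5-bromo-2-[(2-methylbut-3-yn-2-yl)oxy]phenol | Oc1cc(Br)ccc1OC(C)(C)C#C | intermediate
6 | {5-bromo-2-[(2-methylbut-3-yn-2-yl)oxy]phenoxy}(tert-butyl)dimethylsilane | CC(C)(C)[Si](C)(C)Oc1cc(Br)ccc1OC(C)(C)C#C | intermediate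
7 | 6-bromo-8-(tert-butyldimethylsilyloxy)-2,2-dimethyl-2H-chromene | CC(C)(C)[Si](C)(C)Oc1cc(Br)cc2c1OC(C)(C)C=C2 | intermediate
8 | 2,3-dihydro-4H-pyran-4-one | O=C1CCOC=C1 | starting material
9 | 2-chloro-3-(phenylsulfanyl)tetrahydro-4H-pyran-4-one (not isolated) | O=C1CCOC(Cl)C1Sc1ccccc1 | intermediate
10 | 5-(phenylsulfanyl)-2,3-dihydro-4H-pyran-4-one | O=C1CCOC=C1Sc1ccccc1 | intermediate
11 | lithium 5-(phenylsulfanyl)-2H-pyran-4-olate (not isolated) | [Li+].[O-]C1=CCOC=C1Sc1ccccc1 | intermediate
12 | chlorozinc 5-(phenylsulfanyl)-2H-pyran-4-olate (not isolated) | Cl[Zn]OC1=CCOC=C1Sc1ccccc1 | intermediate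
13 | racemic 3-[8-(tert-butyldimethylsilyloxy)-2,2-dimethyl-2H-chromen-6-yl]-5-(phenylsulfanyl)-2,3-dihydro-4H-pyran-4-one | O=C1C(c2cc(O[Si](C)(C)C(C)(C)C)c3c(c2)C=CC(C)(C)O3)COC=C1Sc1ccccc1 | intermediate
14 | racemic 3-[8-(tert-butyldimethylsilyloxy)-2,2-dimethyl-2H-chromen-6-yl]-5-(phenylsulfinyl)-2,3-dihydro-4H-pyran-4-one, epimers at sulfur | O=C1C(c2cc(O[Si](C)(C)C(C)(C)C)c3c(c2)C=CC(C)(C)O3)COC=C1S(=O)c1ccccc1 | intermediate
15 | 1,1-dimethoxy-3-(trimethylsilyloxy)buta-1,3-diene | COC(OC)=CC(=C)O[Si](C)(C)C | starting material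
16 | cis-fused 3-aryl-5,5-dimethoxy-4a-(phenylsulfinyl)-7-(trimethylsilyloxy)-2,3,4a,5,8,8a-hexahydro-4H-chromen-4-one, aryl as in 14, diastereomer mixture (not isolated) | COC1(OC)C=C(O[Si](C)(C)C)CC2OCC(c3cc(O[Si](C)(C)C(C)(C)C)c4c(c3)C=CC(C)(C)O4)C(=O)C12S(=O)c1ccccc1 | intermediate
17 | 3-aryl-5,5-dimethoxy-7-(trimethylsilyloxy)-2,3,5,8-tetrahydro-4H-chromen-4-one, aryl as in 14 (not isolated) | COC1(OC)C=C(O[Si](C)(C)C)CC2=C1C(=O)C(c1cc(O[Si](C)(C)C(C)(C)C)c3c(c1)C=CC(C)(C)O3)CO2 | intermediate
18 | racemic 3-[8-(tert-butyldimethylsilyloxy)-2,2-dimethyl-2H-chromen-6-yl]-5-methoxy-7-(trimethylsilyloxy)chroman-4-one (not isolated) | COc1cc(O[Si](C)(C)C)cc2c1C(=O)C(c1cc(O[Si](C)(C)C(C)(C)C)c3c(c1)C=CC(C)(C)O3)CO2 | intermediate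
19 | racemic 3-[8-(tert-butyldimethylsilyloxy)-2,2-dimethyl-2H-chromen-6-yl]-7-hydroxy-5-methoxychroman-4-one | COc1cc(O)cc2c1C(=O)C(c1cc(O[Si](C)(C)C(C)(C)C)c3c(c1)C=CC(C)(C)O3)CO2 | intermediate
20 | racemic 3-[8-(tert-butyldimethylsilyloxy)-2,2-dimethyl-2H-chromen-6-yl]-5-methoxy-7-(triisopropylsilyloxy)chroman-4-one | COc1cc(O[Si](C(C)C)(C(C)C)C(C)C)cc2c1C(=O)C(c1cc(O[Si](C)(C)C(C)(C)C)c3c(c1)C=CC(C)(C)O3)CO2 | intermediate
21 | (3R,4R)-3-[8-(tert-butyldimethylsilyloxy)-2,2-dimethyl-2H-chromen-6-yl]-5-methoxy-7-(triisopropylsilyloxy)chroman-4-ol | COc1cc(O[Si](C(C)C)(C(C)C)C(C)C)cc2c1[C@H](O)[C@H](c1cc(O[Si](C)(C)C(C)(C)C)c3c(c1)C=CC(C)(C)O3)CO2 | intermediate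
22 | (3R)-3-[8-(tert-butyldimethylsilyloxy)-2,2-dimethyl-2H-chromen-6-yl]-5-methoxy-7-(triisopropylsilyloxy)chroman-4-one | COc1cc(O[Si](C(C)C)(C(C)C)C(C)C)cc2c1C(=O)[C@H](c1cc(O[Si](C)(C)C(C)(C)C)c3c(c1)C=CC(C)(C)O3)CO2 | intermediate
23 | (3R)-7-hydroxy-3-(8-hydroxy-2,2-dimethyl-2H-chromen-6-yl)-5-methoxychroman-4-one | COc1cc(O)cc2c1C(=O)[C@H](c1cc(O)c3c(c1)C=CC(C)(C)O3)CO2 | target

Total step count: 12. Longest linear sequence: 11 steps (steps 1–4, then 6–12). Step 5 is the one-step side branch.

**Steps most likely to fail**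

1. Step 8.
- What may go wrong: the cycloaddition may be too slow because O1 feeds electron density into C8a. The diene may be used up by hydrolysis or by the sulfenic acid that is released. The enone may react as a 1-oxadiene in an inverse-demand hetero-Diels–Alder reaction. A stepwise Michael addition may be followed by β-elimination of O1 and opening of ring C.
- Fallback (known chemistry only): ring A is bought instead of built. The sequence sets out from bromide 7 and comes back at 20. Commercial 5,7-dihydroxychroman-4-one F1 is silylated at the non-chelated 7-OH (TIPSCl, imidazole, DMF) to give 5-hydroxy-7-(triisopropylsilyloxy)chroman-4-one F2. The hydrogen-bonded 5-OH is then methylated under neutral conditions (MeI, Ag2O, DMF) to give 5-methoxy-7-(triisopropylsilyloxy)chroman-4-one F3. Palladium-catalysed α-arylation of F3 with 7 (Pd(dba)2, P(t-Bu)3, NaOt-Bu, THF, 50 °C), an established entry to isoflavanones, gives 20. Steps 10–12 follow unchanged.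

2. Step 6.
- What may go wrong: the enolate may open ring C by β-elimination of O1. Proton transfer from the more acidic product may stall conversion. The vinyl sulfide may slow the catalyst.
- Fallback: the order of arylation and annulation is reversed, setting out from 10 and coming back at 20. Oxidation of 10 (mCPBA, CH2Cl2, −78 °C) gives 5-(phenylsulfinyl)-2,3-dihydro-4H-pyran-4-one F4. This is submitted with 15 to the cycloaddition–aromatisation of step 8 and gives 7-hydroxy-5-methoxychroman-4-one F5. Silylation (TIPSCl, imidazole, DMF) leads to 5-methoxy-7-(triisopropylsilyloxy)chroman-4-one F3, and its α-arylation with 7 under the conditions given above gives 20. The C3–C1′ bond is then made on a chromanone, where the ring-opening pathway would expel only a phenoxide rather than a β-keto enolate and where the reaction type is established.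

3. Step 10.
- What may go wrong: hydride transfer to a carbonyl flanked by the 5-OMe group and deactivated by three oxygen donors may be slow. Racemisation of C3 may not keep pace with reduction, so that enantio- and diastereoselectivity erode. The electron-rich benzylic alcohol may ionise and dehydrate in the formate medium.
- Fallback: C3 is set by enantioselective protonation rather than by reduction, setting out from 20 and coming back at 22. Enolisation and O-acylation (KHMDS, allyl chloroformate, THF, −78 °C) give allyl 3-[8-(tert-butyldimethylsilyloxy)-2,2-dimethyl-2H-chromen-6-yl]-5-methoxy-7-(triisopropylsilyloxy)-2H-chromen-4-yl carbonate F6. Catalytic enantioselective decarboxylative protonation (Pd2(dba)3, t-Bu-PHOX, Meldrum's acid, dioxane, rt), a reaction type shown on isoflavanone enolates, gives 22 directly. The ligand enantiomer that leads to the (R) series is identified in a trial run. Step 11 is skipped and step 12 follows.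

**Further compounds**
F1 | step 8 | 5,7-dihydroxychroman-4-one (purchased) | O=C1CCOc2cc(O)cc(O)c12
F2 | step 8 | 5-hydroxy-7-(triisopropylsilyloxy)chroman-4-one | CC(C)[Si](Oc1cc(O)c2C(=O)CCOc2c1)(C(C)C)C(C)C
F3 | step 8 | 5-methoxy-7-(triisopropylsilyloxy)chroman-4-one | COc1cc(O[Si](C(C)C)(C(C)C)C(C)C)cc2c1C(=O)CCO2
F4 | step 6 | 5-(phenylsulfinyl)-2,3-dihydro-4H-pyran-4-one | O=C1CCOC=C1S(=O)c1ccccc1
F5 | step 6 | 7-hydroxy-5-methoxychroman-4-one | COc1cc(O)cc2c1C(=O)CCO2
F6 | step 10 | allyl 3-[8-(tert-butyldimethylsilyloxy)-2,2-dimethyl-2H-chromen-6-yl]-5-methoxy-7-(triisopropylsilyloxy)-2H-chromen-4-yl carbonate | C=CCOC(=O)OC1=C(c2cc(O[Si](C)(C)C(C)(C)C)c3c(c2)C=CC(C)(C)O3)COc2cc(O[Si](C(C)C)(C(C)C)C(C)C)cc(OC)c12
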